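**Plan**
- Cuts, in retrosynthetic order: the O18 acetate, C12–C13 (Suzuki–Miyaura, chloroprene), and C11=C12 (Wittig carbon). The 8-OH/C17 methyl then goes back to an 8(17)-methylene and the 6-OH to a C6 enol ether. Last, ring B is cut at C9–C10 and C7–C8.
- Enabling feature: on ring A the quaternary carbons C4 and C10 are 1,3-related and carry C18 and C9 on the same face. An O18–C11 ester can therefore hold C9 over C10 of the ring A diene C10=C5–C6(OEt)=C7.
- Forward: ring A comes from 2,6-dimethylcyclohexanone and is converted into a dienyl allenoate. One cycloaddition closes ring B and a seven-membered lactone bridge. The bridge is then opened and C11 is grown into the C11–C16 chain.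
- Stereochemistry: C4 comes from a Pd/(R)-t-BuPHOX decarboxylative allylation, and C10 is relayed from C4 through the tether. C9 is set by dienolate protonation anti to C20, and C5 by enol ether protonation anti to C19/C20. C6 is set by SmI2 (equatorial OH), and C8 by epoxidation anti to C20 followed by hydride opening.

Key step: step 8

Assumption: labdane numbering is used for all bicyclic compounds (C18 = CH2O on C4, C19 and C20 = methyls on C4 and C10, C17 on C8, C11 on C9). "Pentanor" means C12–C16 are missing and "tetranor" means C13–C16 are missing. "Upper face" is the face that carries C18, H-5 and H-9 in the target, and "lower face" the one that carries C19 and C20. Commercial 1 is taken as its cis/trans mixture, which is immaterial because that methine becomes sp2 in step 4.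

**Step 1**
Reactants: 1 2,6-dimethylcyclohexanone; 2 allyl chloroformate
Product: 4 allyl 2,6-dimethylcyclohex-1-en-1-yl carbonate, via lithium enolate 3 (not isolated)
Conditions: LiN(SiMe3)2, THF, 0 °C; then 2, −78 °C
Reagents that add atoms: lithium bis(trimethylsilyl)amide, [Li+].C[Si](C)(C)[N-][Si](C)(C)C (lithium of 3 only)
Why: O-acylation of the only possible, tetrasubstituted enolate by a hard chloroformate gives the enol carbonate required for a Tsuji-type allylation, the hindered enolate carbon disfavouring C-acylation.

**Step 2**
Reactants: 4 allyl 2,6-dimethylcyclohex-1-en-1-yl carbonate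
Product: 5 (2R)-2-allyl-2,6-dimethylcyclohexanone (C6 methine as a mixture)
Conditions: Pd2(dba)3 (2.5 mol %), (R)-t-BuPHOX (6 mol %), THF, 25 °C
Reagents that add atoms: none
Why: In this decarboxylative asymmetric allylic alkylation (Tsuji allylation), ionisation and loss of CO2 give a palladium enolate/π-allyl pair whose coupling is steered by the ligand; the (R)-ligand should give the (R)-quaternary carbon (future C4) just as the (S)-ligand gives (S)-2-allyl-2-methylcyclohexanone, and enantiomeric purity can be raised later by recrystallising diol 25.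

**Step 3**
Reactants: 5 (2R)-2-allyl-2,6-dimethylcyclohexanone
Product: 6 (2R)-2,6-dimethyl-2-[(E)-prop-1-en-1-yl]cyclohexanone
Conditions: RuHCl(CO)(PPh3)3 (5 mol %), PhMe, 110 °C
Reagents that add atoms: none
Why: Ruthenium hydride-catalysed alkene isomerisation (hydrometalation/β-hydride elimination) moves the double bond by one position to the more stable (E)-propenyl group and cannot go further because the neighbouring carbon is quaternary.

**Step 4**
Reactants: 6 (2R)-2,6-dimethyl-2-[(E)-prop-1-en-1-yl]cyclohexanone
Product: 8 (R)-2,6-dimethyl-6-[(E)-prop-1-en-1-yl]cyclohex-1-en-1-yl trifluoromethanesulfonate, via potassium enolate 7 (not isolated)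
Conditions: KN(SiMe3)2, THF, −78 → 0 °C; PhNTf2, 0 °C → rt
Reagents that add atoms: potassium bis(trimethylsilyl)amide, [K+].C[Si](C)(C)[N-][Si](C)(C)C (potassium of 7 only); N-phenylbis(trifluoromethanesulfonimide), O=S(=O)(N(c1ccccc1)S(=O)(=O)C(F)(F)F)C(F)(F)F
Why: In this enol triflate formation only the methine side can enolise, and the triflimide traps the enolate on oxygen, as is routine for 2,2,6-trisubstituted cyclohexanones.

**Step 5**
Reactants: 8 (R)-2,6-dimethyl-6-[(E)-prop-1-en-1-yl]cyclohex-1-en-1-yl trifluoromethanesulfonate
Product: 10 (R)-6-(hydroxymethyl)-2,6-dimethylcyclohex-1-en-1-yl trifluoromethanesulfonate, via aldehyde 9 (not isolated)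
Conditions: O3, CH2Cl2–MeOH, −78 °C (Sudan Red 7B end point); NaBH4, −78 → 0 °C
Reagents that add atoms: ozone, [O-][O+]=O
Why: In this chemoselective ozonolysis with reductive work-up, electrophilic ozone should attack the electron-rich disubstituted propenyl bond much faster than the triflate-deactivated, tetrasubstituted ring alkene, and borohydride takes the aldehyde on to the C18 alcohol without touching the quaternary centre.

**Step 6**
Reactants: 10 (R)-6-(hydroxymethyl)-2,6-dimethylcyclohex-1-en-1-yl trifluoromethanesulfonate; 11 tributyl(1-ethoxyvinyl)stannane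
Product: 12 (S)-[2-(1-ethoxyvinyl)-1,3-dimethylcyclohex-2-en-1-yl]methanol
Conditions: Pd(PPh3)4 (10 mol %), CuCl, LiCl, i-Pr2NEt, DMSO, 60 °C; aqueous NH3 work-up
Reagents that add atoms: none
Why: Stille coupling in its CuCl/LiCl-accelerated form, made for congested enol triflates and 1-substituted vinylstannanes, brings in C6–C7 already as an enol ether, so the 2-ethoxydiene is obtained directly; the free alcohol is tolerated and the amine keeps the medium non-acidic.

**Step 7**
Reactants: 12 (S)-[2-(1-ethoxyvinyl)-1,3-dimethylcyclohex-2-en-1-yl]methanol; 13 but-3-ynoic acid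
Product: 15 (S)-[2-(1-ethoxyvinyl)-1,3-dimethylcyclohex-2-en-1-yl]methyl buta-2,3-dienoate, via but-3-ynoate ester 14 (not isolated)
Conditions: 2-chloro-1-methylpyridinium iodide, Et3N, CH2Cl2, 0 °C → rt
Reagents that add atoms: none
Why: Mukaiyama esterification acylates the neopentyl alcohol under basic conditions that spare the enol ether, and triethylamine shifts the propargylic ester to the conjugated allenoate by prototropic rearrangement.

**Step 8**
Reactants: 15 (S)-[2-(1-ethoxyvinyl)-1,3-dimethylcyclohex-2-en-1-yl]methyl buta-2,3-dienoate
Product: 16 tricyclic lactone (4S,9S,10S)-6-ethoxy-pentanorlabda-5,8(17)-dien-11,18-olide (rings A and B plus the O18–C11 lactone bridge on the upper face; H-9 on the lower face)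
Conditions: PhCN (0.01 M), BHT and 2,6-di-tert-butyl-4-methylpyridine (0.1 equiv each), base-washed sealed vessel, 150 °C
Reagents that add atoms: none
Why: Proposed new method: a thermal, concerted but asynchronous [4+2] cycloaddition in which the nucleophilic terminus C7 of the 2-ethoxydiene bonds to the electrophilic central allene carbon C8 while C9 bonds to the fully substituted C10 and the distal C8=C17 bond survives as the exocyclic methylene; the closest known reactions are type 2 intramolecular Diels–Alder reactions of ester-tethered 2-substituted dienes and the intermolecular additions of allenic and acetylenic esters to 2,6,6-trisubstituted 1-vinylcyclohexenes, but a type 2 closure onto a ring-embedded, tetrasubstituted diene terminus has not been described. Ring B closes as the six-membered cycloadduct ring and the lactone as a seven-membered bridge (C4–C18–O–C11–C9–C10–C5) across ring A, the four-atom tether allowing only the 1,3-bridged mode, which is also the electronically matched orientation. C10 is set by C4, because the tether reaches C10 only on the ring A face that carries C18, which puts C9 cis to C18 and C20 cis to C19. C9 is set by the tether as well: C11 has to lie inside the bridge (endo), so H-9 ends on the C20 face, epimeric to the target, and is corrected in step 11. The step needs site (conjugated rather than terminal allene bond), orientation and face selectivity, all secured by tether length and ester activation, while the small ethoxy group eases the s-cis diene next to quaternary C4, the disubstituted C4 favours folding and the polar solvent raises the share of the ester rotamer that can lactonise. The adduct keeps ring B as a boat with a bridgehead-type C5=C6 enol ether, so it should be handled on base-washed media and opened without delay.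

**Step 9**
Reactants: 16 tricyclic lactone
Product: 17 methyl 6-ethoxy-18-hydroxy-pentanorlabda-5,8(17)-dien-11-oate, 9-epi series (CO2Me axial on the upper face)
Conditions: K2CO3, MeOH–THF, rt
Reagents that add atoms: methanol, CO
Why: Base-catalysed transesterification (lactone methanolysis) is driven by release of the strain of the locked boat, changes no stereocentre and leaves the enol ether intact because the medium stays basic.

**Step 10**
Reactants: 17 methyl 6-ethoxy-18-hydroxy-pentanorlabda-5,8(17)-dien-11-oate (9-epi)
Product: 18 methyl 6-ethoxy-18-(triethylsilyloxy)-pentanorlabda-5,8(17)-dien-11-oate (9-epi)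
Conditions: Et3SiCl, imidazole, DMF, 0 °C → rt
Reagents that add atoms: chlorotriethylsilane, CC[Si](Cl)(CC)CC
Why: Standard silylation of a primary alcohol keeps O18 out of the enolate, hydride and oxidation steps that follow and sets it apart from the C11 alcohol made in step 12.

**Step 11**
Reactants: 18 methyl 6-ethoxy-18-(triethylsilyloxy)-pentanorlabda-5,8(17)-dien-11-oate (9-epi)
Product: 20 methyl 6-ethoxy-18-(triethylsilyloxy)-pentanorlabda-5,8(17)-dien-11-oate with H-9 on the upper face (CO2Me equatorial), via lithium dienolate 19 (not isolated)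
Conditions: LiN(i-Pr)2, THF–DMPU, −78 → −30 °C; AcOH in THF, −78 °C
Reagents that add atoms: lithium diisopropylamide, [Li+].CC(C)[N-]C(C)C (lithium of 19 only)
Why: Deprotonation of the β,γ-unsaturated ester gives an extended dienolate, and kinetic (deconjugative) protonation of such dienolates takes place at the α-carbon; here it should come from the upper face because the pseudoaxial C20 on the neighbouring C10 screens the lower one, which inverts C9 to the target configuration (also the more stable epimer) and keeps the 8(17)-methylene in place.

**Step 12**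
Reactants: 20 methyl ester with H-9 on the upper face
Product: 21 6-ethoxy-18-(triethylsilyloxy)-pentanorlabda-5,8(17)-dien-11-ol
Conditions: LiAlH4, Et2O, 0 °C
Reagents that add atoms: none
Why: Hydride reduction of the ester gives the primary alcohol, while the silyl ether, the enol ether and the alkene are inert.

**Step 13**
Reactants: 21 6-ethoxy-18-(triethylsilyloxy)-pentanorlabda-5,8(17)-dien-11-ol
Product: 22 6-ethoxy-18-(triethylsilyloxy)-pentanorlabda-5,8(17)-dien-11-al
Conditions: Pr4N[RuO4] (5 mol %), N-methylmorpholine N-oxide, 4 Å sieves, CH2Cl2, 0 °C → rt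
Reagents that add atoms: none
Why: The Ley–Griffith oxidation is neutral and mild, so the α-branched, β,γ-unsaturated aldehyde should neither epimerise nor slip into conjugation.

**Step 14**
Reactants: 22 6-ethoxy-18-(triethylsilyloxy)-pentanorlabda-5,8(17)-dien-11-al
Product: 23 6-ethoxy-18-(triethylsilyloxy)-tetranorlabda-5,8(17),11-triene (equatorial vinyl on C9)
Conditions: Ph3PCH3Br, KN(SiMe3)2, THF, 0 °C; then 22, −78 → 0 °C
Reagents that add atoms: methyltriphenylphosphonium bromide, C[P+](c1ccccc1)(c1ccccc1)c1ccccc1.[Br-]
Why: In this Wittig methylenation the unstabilised ylide adds to the aldehyde at low temperature faster than it deprotonates it, as is known for 8(17)-methylene decalin carbaldehydes of the albicanal type.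

**Step 15**
Reactants: 23 6-ethoxy-18-(triethylsilyloxy)-tetranorlabda-5,8(17),11-triene
Product: 24 18-hydroxy-tetranorlabda-8(17),11-dien-6-one (trans-decalin, H-5 on the upper face; in equilibrium with its five-membered 6,18-hemiketal)
Conditions: 0.2 M aq HCl–THF, 0 °C → rt, short contact; NaHCO3 quench
Reagents that add atoms: water, O
Why: In this acid-catalysed enol ether hydrolysis with concomitant loss of the triethylsilyl group, the rate-determining protonation of C5 should come from the upper face, opposite axial C19 and C20, giving the trans ring fusion (also the more stable one); it is far faster than enolisation of the resulting ketone, so brief exposure to dilute acid should leave the 8(17)-alkene out of conjugation.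

**Step 16**
Reactants: 24 18-hydroxy-tetranorlabda-8(17),11-dien-6-one
Product: 25 tetranorlabda-8(17),11-diene-6,18-diol (6-OH equatorial, upper face)
Conditions: SmI2, H2O, THF, 0 °C → rt
Reagents that add atoms: none
Why: Single-electron (ketyl) reduction with SmI2/H2O gives the thermodynamically preferred equatorial alcohol, whereas hydride reagents would attack from the open upper face and give the axial epimer; isolated alkenes are inert.

**Step 17**
Reactants: 25 tetranorlabda-8(17),11-diene-6,18-diol
Product: 26 8,17-epoxy-tetranorlabd-11-ene-6,18-diol (epoxide oxygen on the upper face, C17 on the lower face)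
Conditions: mCPBA (1.0 equiv), CH2Cl2, 0 °C
Reagents that add atoms: 3-chloroperoxybenzoic acid, O=C(OO)c1cccc(Cl)c1
Why: In this Prilezhaev epoxidation the 1,1-disubstituted alkene is more nucleophilic than the monosubstituted vinyl group, and the peracid approaches from the upper face because axial C20 blocks the lower one, the usual outcome for labd-8(17)-enes.

**Step 18**
Reactants: 26 8,17-epoxy-tetranorlabd-11-ene-6,18-diol
Product: 27 tetranorlabd-11-ene-6,8,18-triol (8-OH equatorial on the upper face, C17 methyl axial)
Conditions: LiAlH4, THF, 0 °C → reflux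
Reagents that add atoms: none
Why: SN2 hydride opening at the unsubstituted epoxide carbon C17 leaves the C8–O bond untouched, so the epoxide configuration becomes that of the tertiary alcohol.

**Step 19**
Reactants: 27 tetranorlabd-11-ene-6,8,18-triol; 28 chloroprene (2-chlorobuta-1,3-diene)
Product: 30 labda-13(16),14-diene-6,8,18-triol, via B-alkyl-9-BBN adduct 29 (not isolated)
Conditions: 9-BBN (excess), THF, rt; then 28, Pd(OAc)2 (5 mol %), SPhos (10 mol %), aq K3PO4, BHT, THF, 40 °C
Reagents that add atoms: 9-borabicyclo[3.3.1]nonane, [H]B1C2CCCC1CCC2 (stays only in 29)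
Why: Anti-Markovnikov hydroboration of the only remaining alkene puts boron on C12, and a B-alkyl Suzuki–Miyaura coupling, with an electron-rich biarylphosphine to activate the alkenyl chloride, joins C12 to C13 with the diene intact; any O-borylated hydroxyl groups are released by the aqueous base.

**Step 20**
Reactants: 30 labda-13(16),14-diene-6,8,18-triol
Product: 31 target, [(1S,4aR,5S,6S,8R,8aS)-6,8-dihydroxy-1,4a,6-trimethyl-5-(3-methylidenepent-4-en-1-yl)decahydronaphthalen-1-yl]methyl acetate (labdane numbering 4S,5S,6R,8S,9S,10R)
Conditions: Ac2O (1.1 equiv), pyridine, CH2Cl2, 0 °C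
Reagents that add atoms: acetic anhydride, CC(=O)OC(C)=O
Why: In this selective acylation the primary 18-OH should react faster than the secondary 6-OH, which is hemmed in by C4 and C10, and the tertiary 8-OH is inert without an acyl-transfer catalyst.

**Compound list**
1 | 2,6-dimethylcyclohexanone | CC1CCCC(C)C1=O | starting material
2 | allyl chloroformate | C=CCOC(=O)Cl | starting material
3 | lithium 2,6-dimethylcyclohex-1-en-1-olate | CC1CCCC(C)=C1[O-].[Li+] | intermediate
4 | allyl 2,6-dimethylcyclohex-1-en-1-yl carbonate | C=CCOC(=O)OC1=C(C)CCCC1C | intermediate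
5 | (2R)-2-allyl-2,6-dimethylcyclohexanone | C=CC[C@@]1(C)CCCC(C)C1=O | intermediate
6 | (2R)-2,6-dimethyl-2-[(E)-prop-1-en-1-yl]cyclohexanone | C/C=C/[C@@]1(C)CCCC(C)C1=O | intermediate
7 | potassium enolate of 6 | C/C=C/[C@@]1(C)CCCC(C)=C1[O-].[K+] | intermediate
8 | (R)-2,6-dimethyl-6-[(E)-prop-1-en-1-yl]cyclohex-1-en-1-yl triflate | C/C=C/[C@@]1(C)CCCC(C)=C1OS(=O)(=O)C(F)(F)F | intermediate
9 | (S)-6-formyl-2,6-dimethylcyclohex-1-en-1-yl triflate | O=C[C@@]1(C)CCCC(C)=C1OS(=O)(=O)C(F)(F)F | intermediate
10 | (R)-6-(hydroxymethyl)-2,6-dimethylcyclohex-1-en-1-yl triflate | OC[C@@]1(C)CCCC(C)=C1OS(=O)(=O)C(F)(F)F | intermediate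
11 | tributyl(1-ethoxyvinyl)stannane | CCCC[Sn](CCCC)(CCCC)C(=C)OCC | starting material
12 | (S)-[2-(1-ethoxyvinyl)-1,3-dimethylcyclohex-2-en-1-yl]methanol | OC[C@@]1(C)CCCC(C)=C1C(=C)OCC | intermediate
13 | but-3-ynoic acid | C#CCC(=O)O | starting material
14 | but-3-ynoate ester of 12 | C#CCC(=O)OC[C@@]1(C)CCCC(C)=C1C(=C)OCC | intermediate
15 | buta-2,3-dienoate ester of 12 (precursor of the key step) | C=C=CC(=O)OC[C@@]1(C)CCCC(C)=C1C(=C)OCC | intermediate
16 | lactone-bridged cycloadduct (product of the key step) | O=C1OC[C@@]2(C)CCC[C@]3(C)C2=C(OCC)CC(=C)[C@H]13 | intermediate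
17 | 9-epi hydroxy methyl ester | OC[C@@]1(C)CCC[C@]2(C)C1=C(OCC)CC(=C)[C@@H]2C(=O)OC | intermediate
18 | 9-epi methyl ester, 18-O-triethylsilyl ether | CC[Si](CC)(CC)OC[C@@]1(C)CCC[C@]2(C)C1=C(OCC)CC(=C)[C@@H]2C(=O)OC | intermediate
19 | lithium dienolate of 18 | CC[Si](CC)(CC)OC[C@@]1(C)CCC[C@]2(C)C1=C(OCC)CC(=C)C2=C([O-])OC.[Li+] | intermediate
20 | methyl ester with target configuration at C9 | CC[Si](CC)(CC)OC[C@@]1(C)CCC[C@]2(C)C1=C(OCC)CC(=C)[C@H]2C(=O)OC | intermediate
21 | C11 alcohol | CC[Si](CC)(CC)OC[C@@]1(C)CCC[C@]2(C)C1=C(OCC)CC(=C)[C@H]2CO | intermediate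
22 | C11 aldehyde | CC[Si](CC)(CC)OC[C@@]1(C)CCC[C@]2(C)C1=C(OCC)CC(=C)[C@H]2C=O | intermediate
23 | 9-vinyl enol ether | CC[Si](CC)(CC)OC[C@@]1(C)CCC[C@]2(C)C1=C(OCC)CC(=C)[C@H]2C=C | intermediate
24 | 18-hydroxy 6-ketone, trans-decalin | OC[C@@]1(C)CCC[C@]2(C)[C@@H]1C(=O)CC(=C)[C@H]2C=C | intermediate
25 | 6,18-diol | OC[C@@]1(C)CCC[C@]2(C)[C@@H]1[C@H](O)CC(=C)[C@H]2C=C | intermediate
26 | 8,17-epoxide | OC[C@@]1(C)CCC[C@]2(C)[C@@H]1[C@H](O)C[C@@]3(CO3)[C@H]2C=C | intermediate
27 | 9-vinyl 6,8,18-triol | OC[C@@]1(C)CCC[C@]2(C)[C@@H]1[C@H](O)C[C@](C)(O)[C@H]2C=C | intermediate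
28 | chloroprene | C=CC(Cl)=C | starting material
29 | B-(C12-alkyl)-9-BBN | OC[C@@]1(C)CCC[C@]2(C)[C@@H]1[C@H](O)C[C@](C)(O)[C@H]2CCB3C4CCCC3CCC4 | intermediate
30 | labda-13(16),14-diene-6,8,18-triol | OC[C@@]1(C)CCC[C@]2(C)[C@@H]1[C@H](O)C[C@](C)(O)[C@H]2CCC(=C)C=C | intermediate
31 | CNP0317825.1 | C=CC(=C)CC[C@H]1[C@]2(C)CCC[C@](C)(COC(C)=O)[C@H]2[C@H](O)C[C@]1(C)O | target

**Totals**
Total step count: 20. Longest linear sequence: 20 steps, from 1; all other inputs are commercial.

**Steps most likely to fail**

*Step 8.*
- The cycloaddition may be outrun by a [1,5]-hydrogen shift from C20 to C7, by allenoate oligomerisation, or by the reluctance of the ester to adopt the folded rotamer.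
- The fallback gives up the tether. It sets out from 12 and returns at 21.
- The alcohol is silylated (Et3SiCl, imidazole) to the triethylsilyl ether of the diene F1.
- F1 is heated with commercial ethyl buta-2,3-dienoate (toluene, 110–130 °C, or under high pressure). This is the known intermolecular Diels–Alder mode of 2,6,6-trisubstituted 1-vinylcyclohexenes with allenic and acetylenic esters.
- The ethoxy group still fixes the orientation. The face, however, is now chosen only by the small difference between CH3 and CH2OSiEt3 on C4. The ethyl ester cycloadduct of the needed C10 configuration F2 therefore has to be separated from the C10-epimeric cycloadduct F3.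
- Both C9 epimers of F2 are usable, because LiN(i-Pr)2 turns them into the same lithium dienolate F4.
- Protonation of F4 as in step 11 gives the C9-equatorial ethyl ester F5, and LiAlH4 then gives 21.

*Step 11.*
- Deprotonation of the hindered C9–H may be incomplete, protonation may occur at the γ-carbon (conjugation), or facial selectivity may be poor.
- The fallback moves the inversion to the aldehyde level under thermodynamic control. It sets out from 18 and returns at 22.
- LiAlH4 gives the 9-epi C11 alcohol F6, and oxidation as in step 13 gives the axial 9-epi aldehyde F7.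
- F7 is much more acidic than the ester. Brief equilibration with a weak amine base (DBU, CH2Cl2, 0 °C) should move the formyl group from the axial to the equatorial position, which is 22.

*Step 15.*
- Hydrolysis of the hindered enol ether may be slow enough that the 8(17) double bond migrates into conjugation with the new ketone.
- The fallback accepts this migration. It sets out from 23 and returns at 27, bypassing 24–26.
- Longer treatment with 2 M aq HCl–THF gives the conjugated 7-en-6-one F8.
- Weitz–Scheffer epoxidation (H2O2, NaOH, MeOH, 0 °C) attacks only the enone, from the upper face away from C20, to give the 7,8-epoxy 6-ketone F9.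
- SmI2 (THF–MeOH, −78 °C) cleaves the α C–O bond to the 8-hydroxy 6-ketone F10. More SmI2 with H2O at rt then reduces the ketone to the equatorial alcohol, giving 27.

**Further compounds**
F1 | step 8 | triethylsilyl ether of 12 | CC[Si](CC)(CC)OC[C@@]1(C)CCCC(C)=C1C(=C)OCC
F2 | step 8 | ethyl ester cycloadduct, target configuration at C10, C9 as a mixture | CC[Si](CC)(CC)OC[C@@]1(C)CCC[C@]2(C)C1=C(OCC)CC(=C)C2C(=O)OCC
F3 | step 8 | C10-epimeric ethyl ester cycloadduct (removed) | CC[Si](CC)(CC)OC[C@@]1(C)CCC[C@@]2(C)C1=C(OCC)CC(=C)C2C(=O)OCC
F4 | step 8 | lithium dienolate of F2 | CC[Si](CC)(CC)OC[C@@]1(C)CCC[C@]2(C)C1=C(OCC)CC(=C)C2=C([O-])OCC.[Li+]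
F5 | step 8 | ethyl ester with target configuration at C9 | CC[Si](CC)(CC)OC[C@@]1(C)CCC[C@]2(C)C1=C(OCC)CC(=C)[C@H]2C(=O)OCC
F6 | step 11 | 9-epi C11 alcohol | CC[Si](CC)(CC)OC[C@@]1(C)CCC[C@]2(C)C1=C(OCC)CC(=C)[C@@H]2CO
F7 | step 11 | 9-epi C11 aldehyde | CC[Si](CC)(CC)OC[C@@]1(C)CCC[C@]2(C)C1=C(OCC)CC(=C)[C@@H]2C=O
F8 | step 15 | 18-hydroxy-tetranorlabda-7,11-dien-6-one | OC[C@@]1(C)CCC[C@]2(C)[C@@H]1C(=O)C=C(C)[C@H]2C=C
F9 | step 15 | 7,8-epoxy 6-ketone, oxygen on the upper face | OC[C@@]1(C)CCC[C@]2(C)[C@@H]1C(=O)[C@@H]3O[C@]3(C)[C@H]2C=C
F10 | step 15 | 8,18-dihydroxy 6-ketone | OC[C@@]1(C)CCC[C@]2(C)[C@@H]1C(=O)C[C@](C)(O)[C@H]2C=C
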